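**Retrosynthetic overview**
- The biaryl bond is cut last: Suzuki–Miyaura coupling of a 2-bromo-7-methyljuglone with an 8-borylated 7-methyl-4-oxochromene-5-carboxylic acid.
- Key disconnection: the pyranone O1–C2 bond and the 5-carboxyl group of the chromone come from the quinone ring of a 6-bromo-7-methyljuglone, by oxygen insertion into C1–C2 and reclosure of the peri hydroxyl onto C2 (a C–O bond-forming ring contraction).
- Both juglones come from Diels–Alder annulation of vinylketene silyl acetals onto benzoquinones; one bromine is placed by the dienophile (C2), the other by the diene (C6).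
- Order of ring formation: ring A of each naphthoquinone, then the pyranone ring, then the biaryl bond.
- All carbon comes from methyl 3-methylbut-2-enoate and two benzoquinones.

Assumption: the target has no stereocentre and its SMILES fixes no configuration of the biaryl axis, so it is made as the one constitution drawn, without a stereocontrol step.

Step 1
Reactants: 1 methyl 3-methylbut-2-enoate
Product: 2 1-methoxy-3-methyl-1-(trimethylsilyloxy)buta-1,3-diene
Conditions: LiN(iPr)2 (1.1 equiv), THF, −78 °C; Me3SiCl (1.3 equiv), −78 °C to rt; distil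
Reagents that add atoms: chlorotrimethylsilane, C[Si](C)(C)Cl
Why: the amide base removes a gamma proton of the enoate and the extended enolate is trapped on oxygen by the silyl chloride, the standard gamma-deprotonation/O-silylation route to a vinylketene silyl acetal.

Step 2
Reactants: 2 1-methoxy-3-methyl-1-(trimethylsilyloxy)buta-1,3-diene; 3 2,5-dibromo-1,4-benzoquinone
Product: 5 2-bromo-5-hydroxy-7-methylnaphthalene-1,4-dione, via Diels–Alder cycloadduct 4 (not isolated)
Conditions: CH2Cl2, −30 °C to rt; then 1 M HCl, THF, rt
Reagents that add atoms: none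
Why: Brassard-type regiospecific Diels–Alder annulation in which the nucleophilic CH2 terminus of 2 attacks the unsubstituted carbon of a bromo-ene unit and the acetal carbon bonds to the bromine-bearing carbon, after which loss of HBr and methanol and desilylation aromatise ring A and leave the second bromine at C2, next to the carbonyl that is not peri to the new hydroxyl.

Step 3
Reactants: 1 methyl 3-methylbut-2-enoate
Product: 7 methyl 2-bromo-3-methylbut-2-enoate, via vicinal dibromide 6 (not isolated)
Conditions: Br2 (1.05 equiv), CH2Cl2, 0 °C; then Et3N (2.5 equiv), reflux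
Reagents that add atoms: bromine, BrBr
Why: bromine adds across the trisubstituted alkene and E2 loss of HBr through the acidic alpha hydrogen gives the alpha-bromo enoate (bromination/dehydrobromination).

Step 4
Reactants: 7 methyl 2-bromo-3-methylbut-2-enoate
Product: 8 2-bromo-1-methoxy-3-methyl-1-(trimethylsilyloxy)buta-1,3-diene
Conditions: LiN(iPr)2 (1.1 equiv), Me3SiCl (1.5 equiv, present from the start), THF, −78 °C to 0 °C; pentane, filter, concentrate
Reagents that add atoms: chlorotrimethylsilane, C[Si](C)(C)Cl
Why: the same gamma-deprotonation/O-silylation as in step 1, run with an internal silyl quench so that the alpha-bromo dienolate is trapped before it can decompose.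

Step 5
Reactants: 8 2-bromo-1-methoxy-3-methyl-1-(trimethylsilyloxy)buta-1,3-diene; 9 1,4-benzoquinone
Product: 12 6-bromo-5-hydroxy-7-methylnaphthalene-1,4-dione, via Diels–Alder cycloadduct 10 (not isolated), via bromonaphthalenetriol 11 (not isolated)
Conditions: 9 (3 equiv), CH2Cl2, −20 °C to rt; then 1 M HCl, THF, rt, air
Reagents that add atoms: none
Why: Diels–Alder reaction of the vinylketene acetal with the symmetrical quinone (no regiochemical issue), acid-promoted enolisation and 1,4-elimination of methanol aromatise ring A, and the excess benzoquinone oxidises triol 11 to the quinone; the bromine sits on the diene carbon next to the acetal carbon and therefore ends at C6, ortho to the hydroxyl.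

Step 6
Reactants: 12 6-bromo-5-hydroxy-7-methylnaphthalene-1,4-dione
Product: 15 8-bromo-7-methyl-4-oxo-4H-chromene-5-carboxylic acid, via benzoxepinedione 13 (not isolated), via keto aldehyde acid 14 (not isolated)
Conditions: bis[3,5-bis(trifluoromethyl)phenyl] diselenide (5 mol %), 50% aq. H2O2 (1.3 equiv), (CF3)2CHOH, 25 °C; then TsOH (10 mol %), 45 °C
Reagents that add atoms: hydrogen peroxide, OO (net source of the added oxygen); water, O (opens lactone 13, the same amount is lost again on ring closure)
Why: Proposed new method: the arylperoxyseleninic acid formed in situ adds to C1, the only carbonyl not locked in the hydrogen-bonded vinylogous-acid chelate with the peri hydroxyl, and the vinyl carbon C2 migrates to oxygen in preference to the electron-poor aryl carbon (ortho acyl, para bromine), which makes the new C2–O bond; water opens enol lactone 13 to the 2-hydroxyaryl beta-keto aldehyde 14, whose phenol adds to the aldehyde and dehydrates to the pyranone, so the quinone C1 becomes the 5-carboxyl group and the peri oxygen becomes O1; the closest known reactions are the areneseleninic acid/H2O2 Baeyer–Villiger oxidation of enones and enals to enol esters and the acid-catalysed cyclodehydration of 2-hydroxyaryl beta-keto aldehydes to chromones, while Baeyer–Villiger cleavage of a juglone and its ring contraction to a chromone-5-carboxylic acid have not been described.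

Step 7
Reactants: 15 8-bromo-7-methyl-4-oxo-4H-chromene-5-carboxylic acid; 5 2-bromo-5-hydroxy-7-methylnaphthalene-1,4-dione
Product: 17 8-(5-hydroxy-7-methyl-1,4-dioxo-1,4-dihydronaphthalen-2-yl)-7-methyl-4-oxo-4H-chromene-5-carboxylic acid, via chromone pinacol boronate 16 (not isolated)
Conditions: B2pin2 (1.1 equiv), Pd(OAc)2 (5 mol %), 2-dicyclohexylphosphino-2',6'-dimethoxybiphenyl (SPhos, 10 mol %), KOAc (4 equiv), 1,4-dioxane, 90 °C; then 5 (1.2 equiv), K3PO4 (3 equiv), H2O (10 vol %), 50 °C; aq. HCl work-up
Reagents that add atoms: bis(pinacolato)diboron, CC1(C)OB(OC1(C)C)B1OC(C)(C)C(C)(C)O1 (boryl group of 16 only; none of its atoms stay in 17)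
Why: Miyaura borylation of the hindered aryl bromide followed in the same flask by Suzuki–Miyaura coupling with the activated vinylogous acyl bromide 5, where the electron-rich biarylphosphine supports coupling to a biaryl with three ortho substituents, the acid and the phenol are carried as potassium salts, and the mild phosphate base spares the quinone.

**Compound list**
1 | methyl 3-methylbut-2-enoate | COC(=O)C=C(C)C | starting material
2 | 1-methoxy-3-methyl-1-(trimethylsilyloxy)buta-1,3-diene (E/Z mixture at C1=C2) | COC(O[Si](C)(C)C)=CC(C)=C | intermediate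
3 | 2,5-dibromo-1,4-benzoquinone | O=C1C=C(Br)C(=O)C=C1Br | starting material
4 | 2,4a-dibromo-5-methoxy-7-methyl-5-(trimethylsilyloxy)-4a,5,8,8a-tetrahydronaphthalene-1,4-dione (racemic, cis-fused) | O=C1C(Br)=CC(=O)C2(Br)C(OC)(O[Si](C)(C)C)C=C(C)CC12 | intermediate
5 | 2-bromo-5-hydroxy-7-methylnaphthalene-1,4-dione | Cc1cc(O)c2C(=O)C=C(Br)C(=O)c2c1 | intermediate
6 | methyl 2,3-dibromo-3-methylbutanoate (racemic) | COC(=O)C(Br)C(C)(C)Br | intermediate
7 | methyl 2-bromo-3-methylbut-2-enoate | COC(=O)C(Br)=C(C)C | intermediate
8 | 2-bromo-1-methoxy-3-methyl-1-(trimethylsilyloxy)buta-1,3-diene (E/Z mixture at C1=C2) | COC(O[Si](C)(C)C)=C(Br)C(C)=C | intermediate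
9 | 1,4-benzoquinone | O=C1C=CC(=O)C=C1 | starting material
10 | 6-bromo-5-methoxy-7-methyl-5-(trimethylsilyloxy)-4a,5,8,8a-tetrahydronaphthalene-1,4-dione (racemic, cis-fused) | O=C1C=CC(=O)C2C1CC(C)=C(Br)C2(OC)O[Si](C)(C)C | intermediate
11 | 6-bromo-7-methylnaphthalene-1,4,5-triol | Cc1cc2c(O)ccc(O)c2c(O)c1Br | intermediate
12 | 6-bromo-5-hydroxy-7-methylnaphthalene-1,4-dione | Cc1cc2C(=O)C=CC(=O)c2c(O)c1Br | intermediate
13 | 7-bromo-6-hydroxy-8-methyl-2-benzoxepine-1,5-dione | Cc1cc2C(=O)OC=CC(=O)c2c(O)c1Br | intermediate
14 | 4-bromo-3-hydroxy-5-methyl-2-(3-oxopropanoyl)benzoic acid | Cc1cc(C(=O)O)c(C(=O)CC=O)c(O)c1Br | intermediate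
15 | 8-bromo-7-methyl-4-oxo-4H-chromene-5-carboxylic acid | Cc1cc(C(=O)O)c2c(=O)ccoc2c1Br | intermediate
16 | 7-methyl-4-oxo-8-(4,4,5,5-tetramethyl-1,3,2-dioxaborolan-2-yl)-4H-chromene-5-carboxylic acid | Cc1cc(C(=O)O)c2c(=O)ccoc2c1B1OC(C)(C)C(C)(C)O1 | intermediate
17 | 8-(5-hydroxy-7-methyl-1,4-dioxo-1,4-dihydronaphthalen-2-yl)-7-methyl-4-oxo-4H-chromene-5-carboxylic acid | Cc1cc(O)c2c(c1)C(=O)C(c1c(C)cc(C(=O)O)c3c(=O)ccoc13)=CC2=O | target

**Totals**
Total step count: 7. Longest linear sequence: 5 steps (steps 3, 4, 5, 6, 7; 1 to 7 to 8 to 12 to 15 to 17).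

**Steps most likely to fail**

Step 6 (the new ring contraction). The aryl carbon could migrate instead of C2, peroxide could attack the chelated C4 carbonyl in a Dakin-type reaction, or aldehyde 14 could be over-oxidised before it cyclises. The fallback uses known chemistry, sets out from diene 8 and comes back at 15. Diene 8 is heated with the known acetylenic keto ester methyl 4-oxopent-2-ynoate F1 (toluene, 80 °C; then dilute HCl). This Diels–Alder/aromatisation is steered by the ketone, the stronger acceptor, so the acetal carbon ends next to the acetyl group and gives methyl 2-acetyl-4-bromo-3-hydroxy-5-methylbenzoate F2. Condensation with Me2NCH(OMe)2 gives the enaminone methyl 4-bromo-2-[(2E)-3-(dimethylamino)prop-2-enoyl]-3-hydroxy-5-methylbenzoate F3. F3 closes under acid (TsOH, toluene, 80 °C) to methyl 8-bromo-7-methyl-4-oxo-4H-chromene-5-carboxylate F4, the classical enaminone chromone synthesis. Acid hydrolysis of the ester (aq. HCl, AcOH, reflux; chromones tolerate acid but not hydroxide) gives 15.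

Step 4 (the 2-bromo diene). The alpha-bromo dienolate may lose bromide, or diene 8 may be too labile or too sluggish for step 5. The fallback puts the halogen on after the ring contraction; it sets out from diene 2 and benzoquinone 9 and comes back at boronate 16. Annulation of 2 onto 9 under the conditions of step 5 gives 5-hydroxy-7-methylnaphthalene-1,4-dione F5. The ring contraction of step 6 turns it into 7-methyl-4-oxo-4H-chromene-5-carboxylic acid F6. Electrophilic iodination (N-iodosuccinimide, CF3SO3H, 0 °C) then gives 8-iodo-7-methyl-4-oxo-4H-chromene-5-carboxylic acid F7. C8 is ortho to both the ring oxygen and the methyl group, whereas C6 is wedged between the methyl and carboxyl groups, so C8 is the expected site; this regiochemistry is the weak point of the fallback. F7 takes the place of 15 in the borylation of step 7 and gives 16.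

Step 7 (one-pot borylation and coupling). The ortho-oxygenated, electron-poor boronate may protodeboronate, and bromoquinone 5 with its free phenol may be hydrolysed by the base or reduced by residual diboron. The fallback builds the juglone after the biaryl bond; it sets out from 15 and comes back at 17. Boronate 16 is made as in step 7 but isolated, then coupled with an excess (3 equiv) of the hydroxyl-free, symmetrical dibromoquinone 3 (Pd(OAc)2, SPhos, K3PO4, toluene/water, 40 °C). This gives 8-(4-bromo-3,6-dioxocyclohexa-1,4-dien-1-yl)-7-methyl-4-oxo-4H-chromene-5-carboxylic acid F8. Ring A of the juglone is then built by the Diels–Alder annulation of step 2 with diene 2 (2.5 equiv, the first equivalent silylating the acid). The remaining bromine again directs the acetal carbon, so the hydroxyl ends peri to the carbonyl remote from the aryl group, and 17 results.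

**Further compounds**
F1 | step 6 | methyl 4-oxopent-2-ynoate | CC(=O)C#CC(=O)OC
F2 | step 6 | methyl 2-acetyl-4-bromo-3-hydroxy-5-methylbenzoate | COC(=O)c1cc(C)c(Br)c(O)c1C(C)=O
F3 | step 6 | methyl 4-bromo-2-[(2E)-3-(dimethylamino)prop-2-enoyl]-3-hydroxy-5-methylbenzoate | COC(=O)c1cc(C)c(Br)c(O)c1C(=O)/C=C/N(C)C
F4 | step 6 | methyl 8-bromo-7-methyl-4-oxo-4H-chromene-5-carboxylate | COC(=O)c1cc(C)c(Br)c2occc(=O)c12
F5 | step 4 | 5-hydroxy-7-methylnaphthalene-1,4-dione | Cc1cc(O)c2C(=O)C=CC(=O)c2c1
F6 | step 4 | 7-methyl-4-oxo-4H-chromene-5-carboxylic acid | Cc1cc(C(=O)O)c2c(=O)ccoc2c1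
F7 | step 4 | 8-iodo-7-methyl-4-oxo-4H-chromene-5-carboxylic acid | Cc1cc(C(=O)O)c2c(=O)ccoc2c1I
F8 | step 7 | 8-(4-bromo-3,6-dioxocyclohexa-1,4-dien-1-yl)-7-methyl-4-oxo-4H-chromene-5-carboxylic acid | Cc1cc(C(=O)O)c2c(=O)ccoc2c1C1=CC(=O)C(Br)=CC1=O
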